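**Strategy.** Ring B is grown on the ring A oxygen instead of being coupled to it. Its C1'(O-aryl)–C2'(OH)–C3'H edge is the chain of an aryloxyacetone and its C4'(CH3)–C5'H–C6'(CH2OH) edge that of a 5-silyloxypent-3-yn-2-one. One base-mediated Michael–aldol [3+3] benzannulation therefore forms C1'–C6' and C3'–C4', closes ring B and leaves the free C2' phenol; the tri-ortho-substituted diaryl ether is never made at an aromatic carbon. The precursor is ring A as 2-(trimethylsilyl)ethyl 2-allyloxy-3-prenyl-6-(2-oxopropoxy)benzoate, whose ester and allyl ether, like the silyl ether of the ynone, come off later without hydroxide or strong acid.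

Key step: step 8

Remark: ring A is numbered from the carboxyl carbon (C1; C2 OH, C3 prenyl, C6 ether oxygen) and ring B with primes from the ether carbon (C1'); tert-butyldimethyl(prop-2-yn-1-yloxy)silane is taken as a purchasable starting material.

**Step 1**
Reactants: 1 2,6-dihydroxybenzoic acid
Product: 2 2-(trimethylsilyl)ethyl 2,6-dihydroxybenzoate
Conditions: Me3SiCH2CH2OH (1.1 equiv), PPh3, DIAD, THF, 0 °C → rt
Reagents that add atoms: 2-(trimethylsilyl)ethanol, C[Si](C)(C)CCO
Why: Mitsunobu esterification, in which the carboxylic acid (far more acidic than the two phenols, which are held in hydrogen bonds to the carboxyl) is the pronucleophile, so only the ester should form and the carboxyl is masked as a group that fluoride can remove later whatever the hindrance around the carbonyl.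

**Step 2**
Reactants: 2 2-(trimethylsilyl)ethyl 2,6-dihydroxybenzoate; 3 chloroacetone
Product: 4 2-(trimethylsilyl)ethyl 2-hydroxy-6-(2-oxopropoxy)benzoate
Conditions: K2CO3 (1.2 equiv), KI (cat.), acetone, 50 °C
Reagents that add atoms: none
Why: Williamson ether synthesis on the symmetric diol, after which the remaining hydroxyl is locked in a hydrogen bond to the ester carbonyl and reacts much more slowly, while the weak base leaves the ketone and the hindered ester alone.

**Step 3**
Reactants: 5 2-methylbut-3-en-2-ol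
Product: 6 tert-butyl 2-methylbut-3-en-2-yl carbonate
Conditions: n-BuLi, THF, 0 °C; Boc2O, 0 °C → rt; H2O
Reagents that add atoms: di-tert-butyl dicarbonate, CC(C)(C)OC(=O)OC(=O)OC(C)(C)C
Why: Acylation of the lithium alkoxide of the tertiary allylic alcohol with Boc2O gives the mixed carbonate, the usual leaving group for palladium-allyl chemistry.

**Step 4**
Reactants: 4 2-(trimethylsilyl)ethyl 2-hydroxy-6-(2-oxopropoxy)benzoate; 6 tert-butyl 2-methylbut-3-en-2-yl carbonate
Product: 7 2-(trimethylsilyl)ethyl 2-[(2-methylbut-3-en-2-yl)oxy]-6-(2-oxopropoxy)benzoate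
Conditions: Pd(PPh3)4 (5 mol %), THF, 0 °C → rt
Reagents that add atoms: none
Why: Tsuji–Trost O-allylation, in which zerovalent palladium ionises 6 to a 1,1-dimethylallylpalladium cation with loss of CO2 and tert-butoxide, the tert-butoxide deprotonates the phenol, and the phenoxide attacks the more substituted allyl terminus under kinetic control to give the tertiary (reverse-prenyl) ether.

**Step 5**
Reactants: 7 2-(trimethylsilyl)ethyl 2-[(2-methylbut-3-en-2-yl)oxy]-6-(2-oxopropoxy)benzoate
Product: 8 2-(trimethylsilyl)ethyl 2-hydroxy-3-(3-methylbut-2-en-1-yl)-6-(2-oxopropoxy)benzoate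
Conditions: xylenes, 130 °C
Reagents that add atoms: none
Why: Aromatic Claisen rearrangement, whose [3,3] shift can end only at C3, the single free ortho position (C1 carries the ester), and which turns the 1,1-dimethylallyl group into the linear 3-methylbut-2-enyl group before tautomerisation restores the hydrogen-bonded phenol.

**Step 6**
Reactants: 8 2-(trimethylsilyl)ethyl 2-hydroxy-3-(3-methylbut-2-en-1-yl)-6-(2-oxopropoxy)benzoate
Product: 9 2-(trimethylsilyl)ethyl 2-(allyloxy)-3-(3-methylbut-2-en-1-yl)-6-(2-oxopropoxy)benzoate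
Conditions: allyl bromide, K2CO3, DMF, 40 °C
Reagents that add atoms: allyl bromide, C=CCBr
Why: Williamson O-allylation of the phenoxide (carbonate deprotonates the phenol, not the ketone) caps the C2 oxygen so that no phenoxide can add to the ynone in step 8, using a group that zerovalent palladium removes later without acid near the prenyl side chain.

**Step 7**
Reactants: 10 tert-butyldimethyl(prop-2-yn-1-yloxy)silane; 11 N-methoxy-N-methylacetamide
Product: 12 5-[(tert-butyldimethylsilyl)oxy]pent-3-yn-2-one
Conditions: n-BuLi, THF, −78 °C; 11, −78 → 0 °C; AcOH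
Reagents that add atoms: none
Why: Acylation of a lithium acetylide with a Weinreb amide, whose chelated tetrahedral adduct survives until the quench, so the ynone should form without over-addition and with the silyl ether intact.

**Step 8**
Reactants: 9 2-(trimethylsilyl)ethyl 2-(allyloxy)-3-(3-methylbut-2-en-1-yl)-6-(2-oxopropoxy)benzoate; 12 5-[(tert-butyldimethylsilyl)oxy]pent-3-yn-2-one
Product: 15 2-(trimethylsilyl)ethyl 2-(allyloxy)-6-[2-hydroxy-4-methyl-6-({[tert-butyl(dimethyl)silyl]oxy}methyl)phenoxy]-3-(3-methylbut-2-en-1-yl)benzoate, via Michael adduct enedione 13 (not isolated), via cyclic aldol 14 (not isolated)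
Conditions: 12 (1.1 equiv), Cs2CO3 (1.5 equiv), DMSO, rt → 50 °C; pH 7 buffer
Reagents that add atoms: none
Why: Proposed new method: carbonate forms the more stabilised enolate of 9 at the aryloxy-bearing C1' (the alpha-oxygen makes this CH2 roughly three pKa units more acidic than the methyl), which adds to the beta carbon of ynone 12 to make C1'-C6' and give enedione 13, whose doubly activated C1'-H lets the E and Z isomers interconvert through an extended dienolate. The C3' methyl enolate of the Z isomer then attacks the C4' carbonyl in a 6-(enolendo)-exo-trig aldol addition (14), and loss of water followed by enolisation of the cyclohexadienone closes ring B as the free C2' phenol, the alkyne having brought the unsaturation so that no oxidant is needed. The closest known reaction type is the base-mediated Michael-aldol [3+3] benzannulation of ketones such as dibenzyl ketones and 1,3-dicarbonyl compounds with alkynones to phenols; an alpha-aryloxy ketone has not been shown as the three-carbon partner. No stereocentre remains, because both sp3 centres of 14 are erased on aromatisation. Two selectivities are required: C1' and not C3' must be the Michael donor, which the oxygen-stabilised enolate secures, and the aldol must join C3' to C4' and not the ynone methyl to C2' (that would give the para-aryloxyphenol isomer), which is favoured because C4' is an unhindered acetyl carbonyl whereas C2' sits next to the fully substituted C1' carrying the ortho-substituted aryloxy group, and because C3'-H is the more acidic of the two methyls. The weak base, the doubly ortho-substituted ester and the ynone being present from the start should keep the C1' carbanion from acylating itself on the neighbouring ester.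

**Step 9**
Reactants: 15 2-(trimethylsilyl)ethyl 2-(allyloxy)-6-[2-hydroxy-4-methyl-6-({[tert-butyl(dimethyl)silyl]oxy}methyl)phenoxy]-3-(3-methylbut-2-en-1-yl)benzoate
Product: 16 2-(trimethylsilyl)ethyl 2-hydroxy-6-[2-hydroxy-4-methyl-6-({[tert-butyl(dimethyl)silyl]oxy}methyl)phenoxy]-3-(3-methylbut-2-en-1-yl)benzoate
Conditions: Pd(PPh3)4 (5 mol %), morpholine (5 equiv), THF, rt
Reagents that add atoms: none
Why: Tsuji–Trost deallylation, in which zerovalent palladium ionises the allyl aryl ether (its ester-flanked phenoxide is a good leaving group) and morpholine captures the allyl fragment, while the trisubstituted prenyl alkene, the silyl groups and the ester are inert.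

**Step 10**
Reactants: 16 2-(trimethylsilyl)ethyl 2-hydroxy-6-[2-hydroxy-4-methyl-6-({[tert-butyl(dimethyl)silyl]oxy}methyl)phenoxy]-3-(3-methylbut-2-en-1-yl)benzoate
Product: 17 2-hydroxy-6-[2-hydroxy-6-(hydroxymethyl)-4-methylphenoxy]-3-(3-methylbut-2-en-1-yl)benzoic acid (CNP0140656.0)
Conditions: TBAF (4 equiv), THF, 0 °C → rt; cold dilute aq. HCl to pH 3
Reagents that add atoms: none
Why: Fluoride-induced desilylation, in which attack at silicon fragments the 2-(trimethylsilyl)ethyl ester to the carboxylate, ethene and Me3SiF regardless of the two ortho substituents and the same reagent cleaves the primary silyl ether, so the ortho-prenyl phenol never meets the strong acid or hot hydroxide that could cyclise it to a chroman.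

**Compound list**
1 | 2,6-dihydroxybenzoic acid | OC(=O)c1c(O)cccc1O | starting material
2 | 2-(trimethylsilyl)ethyl 2,6-dihydroxybenzoate | C[Si](C)(C)CCOC(=O)c1c(O)cccc1O | intermediate
3 | chloroacetone | CC(=O)CCl | starting material
4 | 2-(trimethylsilyl)ethyl 2-hydroxy-6-(2-oxopropoxy)benzoate | CC(=O)COc1cccc(O)c1C(=O)OCC[Si](C)(C)C | intermediate
5 | 2-methylbut-3-en-2-ol | CC(C)(O)C=C | starting material
6 | tert-butyl 2-methylbut-3-en-2-yl carbonate | CC(C)(C=C)OC(=O)OC(C)(C)C | intermediate
7 | 2-(trimethylsilyl)ethyl 2-[(2-methylbut-3-en-2-yl)oxy]-6-(2-oxopropoxy)benzoate | CC(=O)COc1cccc(OC(C)(C)C=C)c1C(=O)OCC[Si](C)(C)C | intermediate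
8 | 2-(trimethylsilyl)ethyl 2-hydroxy-3-(3-methylbut-2-en-1-yl)-6-(2-oxopropoxy)benzoate | CC(=O)COc1ccc(CC=C(C)C)c(O)c1C(=O)OCC[Si](C)(C)C | intermediate
9 | 2-(trimethylsilyl)ethyl 2-(allyloxy)-3-(3-methylbut-2-en-1-yl)-6-(2-oxopropoxy)benzoate | CC(=O)COc1ccc(CC=C(C)C)c(OCC=C)c1C(=O)OCC[Si](C)(C)C | intermediate
10 | tert-butyldimethyl(prop-2-yn-1-yloxy)silane | C#CCO[Si](C)(C)C(C)(C)C | starting material
11 | N-methoxy-N-methylacetamide | CON(C)C(C)=O | starting material
12 | 5-[(tert-butyldimethylsilyl)oxy]pent-3-yn-2-one | CC(=O)C#CCO[Si](C)(C)C(C)(C)C | intermediate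
13 | 2-(trimethylsilyl)ethyl 2-(allyloxy)-6-{[(4Z)-4-({[tert-butyl(dimethyl)silyl]oxy}methyl)-2,6-dioxohept-4-en-3-yl]oxy}-3-(3-methylbut-2-en-1-yl)benzoate (racemic at C1'; E and Z interconvert, the Z isomer that closes is drawn) | CC(=O)/C=C(/CO[Si](C)(C)C(C)(C)C)C(Oc1ccc(CC=C(C)C)c(OCC=C)c1C(=O)OCC[Si](C)(C)C)C(C)=O | intermediate
14 | 2-(trimethylsilyl)ethyl 2-(allyloxy)-6-{[2-({[tert-butyl(dimethyl)silyl]oxy}methyl)-4-hydroxy-4-methyl-6-oxocyclohex-2-en-1-yl]oxy}-3-(3-methylbut-2-en-1-yl)benzoate (mixture of stereoisomers, both centres lost on aromatisation) | CC1(O)C=C(CO[Si](C)(C)C(C)(C)C)C(Oc2ccc(CC=C(C)C)c(OCC=C)c2C(=O)OCC[Si](C)(C)C)C(=O)C1 | intermediate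
15 | 2-(trimethylsilyl)ethyl 2-(allyloxy)-6-[2-hydroxy-4-methyl-6-({[tert-butyl(dimethyl)silyl]oxy}methyl)phenoxy]-3-(3-methylbut-2-en-1-yl)benzoate | C[Si](C)(C)CCOC(=O)c1c(OCC=C)c(CC=C(C)C)ccc1Oc1c(O)cc(C)cc1CO[Si](C)(C)C(C)(C)C | intermediate
16 | 2-(trimethylsilyl)ethyl 2-hydroxy-6-[2-hydroxy-4-methyl-6-({[tert-butyl(dimethyl)silyl]oxy}methyl)phenoxy]-3-(3-methylbut-2-en-1-yl)benzoate | C[Si](C)(C)CCOC(=O)c1c(O)c(CC=C(C)C)ccc1Oc1c(O)cc(C)cc1CO[Si](C)(C)C(C)(C)C | intermediate
17 | 2-hydroxy-6-[2-hydroxy-6-(hydroxymethyl)-4-methylphenoxy]-3-(3-methylbut-2-en-1-yl)benzoic acid | CC(C)=CCc1ccc(Oc2c(O)cc(C)cc2CO)c(C(=O)O)c1O | target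

Total step count: 10.
Longest linear sequence: 8 steps (1, 2, 4, 5, 6, 8, 9, 10).

**Steps most likely to fail**

**Step 8 (Proposed new method).** What may go wrong:
- the aldol may close in the other direction (ynone-derived methyl onto the C2' carbonyl), scrambling the substitution pattern of ring B;
- the Michael addition may go through the methyl-side enolate;
- the C1' carbanion may take the acyl group of the neighbouring ester;
- the product phenoxide may add to unreacted ynone.

Fallback (known chemistry): the ether is made by nucleophilic aromatic substitution on a preformed ring B, which is feasible because the diaryl ether carries only three ortho substituents. It sets out from 2 and returns at 17. O-alkylation of 2 with one equivalent of 6 (Pd(PPh3)4, THF) should give 2-(trimethylsilyl)ethyl 2-hydroxy-6-[(2-methylbut-3-en-2-yl)oxy]benzoate F1, and Claisen rearrangement (xylenes, 130 °C) 2-(trimethylsilyl)ethyl 2,6-dihydroxy-3-(3-methylbut-2-en-1-yl)benzoate F2. Separately, purchased 2-fluoro-5-methylphenol is converted with MOMCl and i-Pr2NEt into 1-fluoro-2-(methoxymethoxy)-4-methylbenzene F3, which is lithiated next to fluorine (n-BuLi, PMDTA, THF, −78 °C) and formylated with DMF to 2-fluoro-3-(methoxymethoxy)-5-methylbenzaldehyde F4. The less hindered C6 phenoxide of F2 displaces the formyl-activated fluoride of F4 (K2CO3, DMF, 80 °C) to give 2-(trimethylsilyl)ethyl 6-[2-formyl-6-(methoxymethoxy)-4-methylphenoxy]-2-hydroxy-3-(3-methylbut-2-en-1-yl)benzoate F5. NaBH4 (MeOH, 0 °C) reduces the aldehyde to 2-(trimethylsilyl)ethyl 2-hydroxy-6-[2-(hydroxymethyl)-6-(methoxymethoxy)-4-methylphenoxy]-3-(3-methylbut-2-en-1-yl)benzoate F6. TBAF (THF) frees 2-hydroxy-6-[2-(hydroxymethyl)-6-(methoxymethoxy)-4-methylphenoxy]-3-(3-methylbut-2-en-1-yl)benzoic acid F7, and brief treatment with dilute HCl in MeOH at room temperature removes the MOM group to reach 17.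

**Step 4.** What may go wrong: slow O-alkylation of the hydrogen-bonded phenoxide, re-ionisation of the tertiary ether at palladium with drift to the linear prenyl ether, and C-allylation of the ketone enolate.

Fallback (no palladium-allyl intermediate): it sets out from 4 and returns at 7. Copper-assisted alkylation with purchased 3-chloro-3-methylbut-1-yne (K2CO3, KI, CuI cat., acetone, 55 °C) should give 2-(trimethylsilyl)ethyl 2-[(2-methylbut-3-yn-2-yl)oxy]-6-(2-oxopropoxy)benzoate F8, a propargylic ether that cannot isomerise to a linear ether. Semihydrogenation (H2, Pd/CaCO3 poisoned with Pb(OAc)2, quinoline, EtOAc, rt) then gives 7.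

**Step 5.** What may go wrong: ionisation of the tertiary ether with loss of isoprene back to the phenol, and acid-promoted cyclisation of the ortho-prenyl phenol during heating.

Fallback (allyl transfer, then side-chain exchange): it sets out from 4 and returns at 8. Allyl bromide with K2CO3 in DMF should give 2-(trimethylsilyl)ethyl 2-(allyloxy)-6-(2-oxopropoxy)benzoate F9, a primary ether that does not ionise. Claisen rearrangement (N,N-diethylaniline, 190 °C) moves the allyl group to C3 and gives 2-(trimethylsilyl)ethyl 3-allyl-2-hydroxy-6-(2-oxopropoxy)benzoate F10. Cross-metathesis with 2-methylbut-2-ene (second-generation Grubbs catalyst, (H2IMes)(PCy3)Cl2Ru=CHPh, CH2Cl2, 40 °C) then converts the allyl into the prenyl group of 8.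

**Further compounds**
F1 | step 8 | 2-(trimethylsilyl)ethyl 2-hydroxy-6-[(2-methylbut-3-en-2-yl)oxy]benzoate | C=CC(C)(C)Oc1cccc(O)c1C(=O)OCC[Si](C)(C)C
F2 | step 8 | 2-(trimethylsilyl)ethyl 2,6-dihydroxy-3-(3-methylbut-2-en-1-yl)benzoate | CC(C)=CCc1ccc(O)c(C(=O)OCC[Si](C)(C)C)c1O
F3 | step 8 | 1-fluoro-2-(methoxymethoxy)-4-methylbenzene | COCOc1cc(C)ccc1F
F4 | step 8 | 2-fluoro-3-(methoxymethoxy)-5-methylbenzaldehyde | COCOc1cc(C)cc(C=O)c1F
F5 | step 8 | 2-(trimethylsilyl)ethyl 6-[2-formyl-6-(methoxymethoxy)-4-methylphenoxy]-2-hydroxy-3-(3-methylbut-2-en-1-yl)benzoate | CC(C)=CCc1ccc(Oc2c(C=O)cc(C)cc2OCOC)c(C(=O)OCC[Si](C)(C)C)c1O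
F6 | step 8 | 2-(trimethylsilyl)ethyl 2-hydroxy-6-[2-(hydroxymethyl)-6-(methoxymethoxy)-4-methylphenoxy]-3-(3-methylbut-2-en-1-yl)benzoate | CC(C)=CCc1ccc(Oc2c(CO)cc(C)cc2OCOC)c(C(=O)OCC[Si](C)(C)C)c1O
F7 | step 8 | 2-hydroxy-6-[2-(hydroxymethyl)-6-(methoxymethoxy)-4-methylphenoxy]-3-(3-methylbut-2-en-1-yl)benzoic acid | CC(C)=CCc1ccc(Oc2c(CO)cc(C)cc2OCOC)c(C(=O)O)c1O
F8 | step 4 | 2-(trimethylsilyl)ethyl 2-[(2-methylbut-3-yn-2-yl)oxy]-6-(2-oxopropoxy)benzoate | CC(=O)COc1cccc(OC(C)(C)C#C)c1C(=O)OCC[Si](C)(C)C
F9 | step 5 | 2-(trimethylsilyl)ethyl 2-(allyloxy)-6-(2-oxopropoxy)benzoate | CC(=O)COc1cccc(OCC=C)c1C(=O)OCC[Si](C)(C)C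
F10 | step 5 | 2-(trimethylsilyl)ethyl 3-allyl-2-hydroxy-6-(2-oxopropoxy)benzoate | CC(=O)COc1ccc(CC=C)c(O)c1C(=O)OCC[Si](C)(C)C
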